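All runs come from a simulation for substances that don't exist; scatter was added.

The flask was stirred at constant volume, and I had to compare four ways of charging and warming it at 15 min.

| flask | electrophile | nucleophile | buffer base | buffer acid | temperature | remark | time |
|---|---|---|---|---|---|---|---|
| summer | 0.050 M | 0.045 M | 0.025 M | 5 mM | 45 °C | run made earlier |  |
| dusk | 0.050 M | 0.045 M | 0.025 M | 3.4 mM | 56 °C | run made earlier |  |
| dawn | 0.050 M | 0.045 M | 0.025 M | 7.5 mM | 45 °C | run made earlier |  |
| spring | 0.050 M | 0.068 M | 0.025 M | 5 mM | 56 °C | run made earlier |  |
| north-east | 0.050 M | 0.0450 M | 0.0250 M | 5.00 mM |  | everything together at the start at 20 °C, warmed to 50 °C at 6.0 min | 15 min |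
| east | 0.050 M (fed, over 6.0 min) | 0.0450 M | 0.0250 M | 5.00 mM | 50 °C | all else is in the flask from the start; the feed brings no volume worth counting | 15 min |
| west | 0.050 M | 0.0450 M | 0.0250 M | 5.00 mM | 50 °C | everything together at the start | 15 min |
| south-west | 0.050 M (fed, over 6.0 min) | 0.0450 M | 0.0250 M | 5.00 mM |  | the addition at 20 °C, then warmed to 50 °C; the feed brings no volume worth counting | 15 min |

- summer (time / min: target / %, electrophile / %): 1.00: 14.2, 85.2; 3.00: 28.2, 71.8; 5.00: 34.2, 65.8; 8.00: 37.9, 62.2; 12.0: 39.6, 60.3; 15.0: 39.9, 59.9
- dusk (time / min: target / %, electrophile / %): 1.00: 21.0, 77.7; 3.00: 35.7, 63.8; 5.00: 38.9, 59.9; 8.00: 41.4, 59.3; 12.0: 41.3, 57.2; 15.0: 41.5, 56.8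
- dawn (time / min: target / %, electrophile / %): 2.50: 24.8, 76.0; 5.00: 31.8, 68.0; 8.00: 35.7, 64.4; 10.0: 36.5, 62.7; 12.0: 37.0, 64.1; 15.0: 37.6, 61.7
- spring (time / min: target / %, electrophile / %): 3.00: 52.3, 49.1; 6.00: 59.3, 40.7; 10.0: 61.5, 37.5; 12.0: 62.6, 36.8; 15.0: 63.5, 36.6

(standard deviation of a reading: 0.5 percentage points)



- the best flask by amount of target, in percent of the electrophile charged; "all alike" if 1.5 percentage points covers them all (north-east / east / west / south-west / all alike)
- amount of target at the end, in percent of the electrophile charged, north-east
- amount of target at the end, in percent of the electrophile charged, east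
- amount of target at the end, in percent of the electrophile charged, west
- amount of target at the end, in percent of the electrophile charged, south-west

In the summer run the target grew by 0.0700 min⁻¹ of the charge between 1.00 min and 3.00 min, but by 0.00425 min⁻¹ between 8.00 min and 12.0 min, which is 16.5 times slower. The fall of electrophile across those intervals accounted for a factor 1.28, and nucleophile spent one for one in coupling for 1.34. A factor 9.57 remained, so the nucleophile able to couple was vanishing faster than coupling spent it.

The ends of the runs pointed to where it went. From summer to dawn, 2.50 mM more buffer acid cost 1.15 mM of target, about half as much. The spring run, which was also warmer than summer, held 23.0 mM more nucleophile and ended with 11.8 mM more target, again about half. So I reckoned one nucleophile lost per buffer acid and two per target, which makes nucleophile the limiting reagent. I call 40.0% the stall level S, the nucleophile charge less the buffer acid, over twice the electrophile charge. The dusk run, hotter than summer, which I had not used for this, read 41.5% at its last reading against an S of 41.6%.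

In the summer run, at 45 °C, the readings put the half-life of the distance to S at 1.95 min. After 6.0 min, north-east, east and south-west each had 9.00 min at 50 °C, which is 4.61 such half-lives. Reckoned at that pace, which I carried over to flasks hotter than summer, even a distance of the whole of S shrinks over these to 1.6 percentage points, so I expected the flasks alike, near S.

The forecast differed: it named north-east best, with 40.3% there, 23.5% in east, 40% in west and 36.5% in south-west, holding that “Feeding starves the nucleophile of partner while it decays”.

The flasks gave 39.6% in north-east, 39.9% in east, 40.3% in west and 39.5% in south-west, a spread inside 1.5 points, so the answer is all alike, around the S of 40.0%.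

    electrophile → decomposition product (k = 4.55 × 10⁻⁴ min⁻¹, Ea = 101 kJ mol⁻¹)
    electrophile + nucleophile → acid + target + leaving group (k = 6.46 M⁻¹ min⁻¹, Ea = 44.0 kJ mol⁻¹)
    protonated nucleophile ⇌ nucleophile + acid, settled at all times (K = 2.00 × 10⁻⁹ M, ΔH = −43.0 kJ mol⁻¹)
    buffer acid ⇌ buffer base + acid, settled at all times (K = 1.30 × 10⁻⁵ M, ΔH = −43.0 kJ mol⁻¹)
    (constants at 50 °C)

East already held 30.3% target at the end of its feed, more than the forecast's 23.5% for the end, and it finished with nucleophile at 0.852% of its charge and protonated nucleophile at 0.0247 M. Carried to a neighbour of west charged with 0.12 M of electrophile, S comes to 16.7%. That neighbour gave 17.3% target, with 82% of its electrophile and 0.14% of its nucleophile left.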